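A ratio of two amounts is what you want from this flask: the target it ends with over the reagent it was given, both as fractions of the starting-material charge.

| flask | starting material | reagent | second substrate | third substrate | temperature | remark | time |
|---|---|---|---|---|---|---|---|
| delta | 20 mM | 0.60 equiv | 1 equiv | 0.20 equiv | 25 °C | the very flask that is asked about, followed so far |  |
| alpha | 20 mM | 1.2 equiv | 1 equiv | 0.20 equiv | 31 °C | run made earlier |  |
| flask | 20 mM | 0.600 equiv | 1.00 equiv | 0.200 equiv | 25 °C |  | 3.0 d |

| run | time / h | target / % | starting material / % |
|---|---|---|---|
| delta | 12.0 | 18 | 82 |
| delta | 25.0 | 22 | 81 |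
| delta | 40.0 | 18 | 80 |
| delta | 50.0 | 21 | 80 |
| delta | 60.0 | 19 | 78 |
| delta | 72.0 | 20 | 83 |
| alpha | 0.667 | 14 | 84 |
| alpha | 2.00 | 25 | 78 |
| alpha | 4.00 | 30 | 68 |
| alpha | 6.00 | 35 | 67 |
| alpha | 8.00 | 35 | 65 |
| alpha | 10.0 | 34 | 65 |

(scatter of a reading: 1.5 percentage points)

- blue: at 3.0 d add reagent, 100% of the amount charged, then wait 40 h
- grey: at 3.0 d take out 90% of the target then present, then wait 40 h
- ochre: at 3.0 d raise the temperature by 15 K, then wait 40 h
- red: change nothing and wait 40 h more

- target that was removed still counts
- the numbers in the tables scatter with a standard deviation of 1.5 percentage points
- additions bring no volume worth counting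

* target, in percent of the starting material first charged, at 3.0 d
* the option that brings most further target ("none" if no option brings more than 2 percentage points) (blue / grey / ochre / red / none)
* target present, with what was taken out counted in, in percent of the starting material first charged, after grey
* target present, with what was taken out counted in, in percent of the starting material first charged, after ochre

Why these two amounts? Time isn't the one to watch, since the delta run, which is this flask followed so far, reads 18% of target at 12.0 h and 20% at 72.0 h, a change of 2 percentage points against a scatter of 1.5 points. Starting material isn't the one either, since that same last delta reading still shows 83% of it, more than the target. Reagent is my candidate: the alpha run, with the same second and third substrate but twice the reagent, ended at 34%, though it was also warmer, so these two runs can't part the two changes. So I treat reagent as the limiting reagent, and the delta run gives 0.333 of target per unit of reagent, the return on reagent, against 0.283 in the alpha run.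

My reckoning then leaves this flask at 20.0%, which is the last delta reading handed back and no check on it. Grey, ochre and red add no reagent, so the return has no new reagent to multiply, whereas blue's fresh dose of 100% of the charge should bring 20 points, against a margin of 2 points.

The forecast says 19.8% now, blue as best, 20% after grey and 20.3% after ochre, reasoning “This reads as reagent spent, with decay competing with product formation.” It expects about 15 points from blue, where I reckon 20 points.

The flask gives 19.4%, best option blue with 24 points gained, 19.4% after grey and 19.4% after ochre, and 0% of the charged reagent is free at 72.0 h.

    starting material + reagent → target (k = 9.80 L mol⁻¹ h⁻¹, Ea = 67.0 kJ mol⁻¹)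
    second substrate + reagent → second product (k = 2.10 L mol⁻¹ h⁻¹, Ea = 65.0 kJ mol⁻¹)
    2 reagent → self-condensation product (k = 18.0 L mol⁻¹ h⁻¹, Ea = 46.0 kJ mol⁻¹)
    third substrate + reagent → third product (k = 190 L mol⁻¹ h⁻¹, Ea = 50.0 kJ mol⁻¹)
    (constants at 25 °C)

On this flask the return promises 20 points from blue's dose, against the 24 points found.

In the neighbouring repeat at 50 °C, with the same charges, the return gives 20.0%; the computed flask ends at 23.8%, with 0% of its reagent free.

The numbers in the tables are calculated on assumed constants, and the scatter is random.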